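The heptanoid chain is numbered C1 (on ring A, the 4-hydroxy-3-methoxyphenyl ring) to C7 (on ring B, the 4-hydroxy-3,5-dimethoxyphenyl ring). Everything rests on unmasking the C3 ketone from a C2–C3 alkyne, exploiting the 1,3-relationship between the C5 oxygen and C3. A dimethylsilyl group on the C5 oxygen is delivered to C3 by platinum-catalysed intramolecular hydrosilylation, which in one operation closes a five-membered oxasilacycle and fixes where the later oxidation places oxygen. The precursor is the (R)-homopropargylic hydrosilyl ether with both phenols benzylated, assembled from a ring A propargylarene and a ring B (R)-epoxide that already carries the C5 stereocenter.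

Key step: step 13

Remark: the (R,R) enantiomer of the cobalt salen catalyst is taken to hydrolyse the (S) enantiomer of a monoalkyl oxirane and to leave the (R)-epoxide. C4 outranks C6 in every intermediate, so the descriptor at C5 stays R from the epoxide to the target.

Step 1
Reactants: 1 syringaldehyde (4-hydroxy-3,5-dimethoxybenzaldehyde)
Product: 2 4-(benzyloxy)-3,5-dimethoxybenzaldehyde
Conditions: BnBr, K2CO3, DMF, 60 °C
Reagents that add atoms: benzyl bromide, BrCc1ccccc1
Why: Williamson ether synthesis on the phenoxide of 1 with a reactive benzylic bromide in DMF should proceed cleanly despite the two flanking methoxy groups, and the benzyl ether so installed survives every later step until the final hydrogenolysis.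

Step 2
Reactants: 2 4-(benzyloxy)-3,5-dimethoxybenzaldehyde
Product: 3 [4-(benzyloxy)-3,5-dimethoxyphenyl]methanol
Conditions: NaBH4, MeOH, 0 °C
Reagents that add atoms: none
Why: Hydride reduction of an aromatic aldehyde by NaBH4 is fast and chemoselective, giving the benzylic alcohol without touching the aryl benzyl ether.

Step 3
Reactants: 3 [4-(benzyloxy)-3,5-dimethoxyphenyl]methanol
Product: 4 2-(benzyloxy)-5-(chloromethyl)-1,3-dimethoxybenzene
Conditions: SOCl2, CH2Cl2, 0 °C to rt
Reagents that add atoms: thionyl chloride, O=S(Cl)Cl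
Why: Deoxychlorination of an electron-rich benzylic alcohol with thionyl chloride is a standard nucleophilic substitution at an activated benzylic carbon, and the chloride is used directly without storage.

Step 4
Reactants: 4 2-(benzyloxy)-5-(chloromethyl)-1,3-dimethoxybenzene; 5 allylmagnesium bromide
Product: 6 2-(benzyloxy)-5-(but-3-en-1-yl)-1,3-dimethoxybenzene
Conditions: THF/Et2O, 0 °C to rt
Reagents that add atoms: none
Why: Uncatalysed SN2 coupling of an allylic Grignard reagent with a benzylic chloride is a dependable route to 4-aryl-1-butenes and brings in C6, C5 and C4 in one operation.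

Step 5
Reactants: 6 2-(benzyloxy)-5-(but-3-en-1-yl)-1,3-dimethoxybenzene
Product: 7 rac-2-{2-[4-(benzyloxy)-3,5-dimethoxyphenyl]ethyl}oxirane
Conditions: mCPBA, CH2Cl2, 0 °C to rt
Reagents that add atoms: 3-chloroperoxybenzoic acid (mCPBA), OOC(=O)c1cccc(Cl)c1
Why: Prilezhaev epoxidation of the monosubstituted alkene by the peracid gives the racemic terminal epoxide, the fully etherified arene being a much poorer partner for the electrophilic oxidant than the alkene.

Step 6
Reactants: 7 rac-2-{2-[4-(benzyloxy)-3,5-dimethoxyphenyl]ethyl}oxirane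
Product: 8 (R)-2-{2-[4-(benzyloxy)-3,5-dimethoxyphenyl]ethyl}oxirane
Conditions: (R,R)-(salen)Co(OAc) [salen = N,N'-bis(3,5-di-tert-butylsalicylidene)cyclohexane-1,2-diaminate] (0.5 mol%), H2O (0.55 equiv), THF, 0 °C to rt
Reagents that add atoms: none
Why: In this hydrolytic kinetic resolution the chiral trivalent cobalt salen complex adds water to the terminal carbon of the (S)-epoxide far faster than to its antipode, so with slightly more than half an equivalent of water the unreacted epoxide should be recovered as the (R)-enantiomer, which is the step that sets the C5 stereocenter of the target.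

Step 7
Reactants: 9 4-(benzyloxy)-3-methoxybenzaldehyde (O-benzylvanillin, purchased)
Product: 10 [4-(benzyloxy)-3-methoxyphenyl]methanol
Conditions: NaBH4, MeOH, 0 °C
Reagents that add atoms: none
Why: Hydride reduction of the aromatic aldehyde by NaBH4 gives the benzylic alcohol chemoselectively, as in step 2.

Step 8
Reactants: 10 [4-(benzyloxy)-3-methoxyphenyl]methanol
Product: 11 1-(benzyloxy)-4-(bromomethyl)-2-methoxybenzene
Conditions: PBr3, Et2O, 0 °C
Reagents that add atoms: phosphorus tribromide, BrP(Br)Br
Why: Conversion of a benzylic alcohol into the bromide with PBr3 is a standard SN2 deoxyhalogenation that the aryl benzyl ether tolerates at low temperature, and the reactive bromide is taken on at once.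

Step 9
Reactants: 11 1-(benzyloxy)-4-(bromomethyl)-2-methoxybenzene; 12 ethynyltrimethylsilane
Product: 14 {3-[4-(benzyloxy)-3-methoxyphenyl]prop-1-yn-1-yl}trimethylsilane, via (trimethylsilyl)ethynylmagnesium bromide 13 (not isolated)
Conditions: 12, EtMgBr, THF, 0 °C to rt; CuBr (10 mol%), then 11, reflux
Reagents that add atoms: none
Why: Copper-catalysed cross-coupling of alkynyl Grignard reagent 13 with a benzylic bromide forms the C1–C2 bond at sp3 carbon, while the silyl cap prevents a second benzylation at the other alkyne terminus.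

Step 10
Reactants: 14 {3-[4-(benzyloxy)-3-methoxyphenyl]prop-1-yn-1-yl}trimethylsilane
Product: 15 1-(benzyloxy)-2-methoxy-4-(prop-2-yn-1-yl)benzene
Conditions: K2CO3 (0.2 equiv), MeOH, 0 °C to rt
Reagents that add atoms: none
Why: Carbonate-catalysed methanolysis of the C(sp)–Si bond (protodesilylation) should free the terminal alkyne under conditions too weakly basic to move the triple bond across the benzylic propargylic CH2.

Step 11
Reactants: 15 1-(benzyloxy)-2-methoxy-4-(prop-2-yn-1-yl)benzene; 8 (R)-2-{2-[4-(benzyloxy)-3,5-dimethoxyphenyl]ethyl}oxirane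
Product: 17 (R)-7-[4-(benzyloxy)-3-methoxyphenyl]-1-[4-(benzyloxy)-3,5-dimethoxyphenyl]hept-5-yn-3-ol, via lithium acetylide 16 (not isolated)
Conditions: 15 (1.5 equiv), n-BuLi, THF, −78 °C; BF3·OEt2; then 8, −78 °C
Reagents that add atoms: none
Why: Yamaguchi–Hirao alkynylation, in which lithium acetylide 16 (formed by deprotonation of the acetylenic C–H, the most acidic site) opens the BF3-activated epoxide by SN2 attack at its unsubstituted carbon, forms the C3–C4 bond and leaves the C–O bond at C5 untouched, so the R configuration of 8 is carried into 17.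

Step 12
Reactants: 17 (R)-7-[4-(benzyloxy)-3-methoxyphenyl]-1-[4-(benzyloxy)-3,5-dimethoxyphenyl]hept-5-yn-3-ol; 18 1,1,3,3-tetramethyldisilazane
Product: 19 {[(R)-7-(4-benzyloxy-3-methoxyphenyl)-1-(4-benzyloxy-3,5-dimethoxyphenyl)hept-5-yn-3-yl]oxy}dimethylsilane
Conditions: neat 18 (excess), 60 °C; volatiles removed in vacuo, used without chromatography
Reagents that add atoms: none
Why: O-Silylation of the secondary alcohol by the disilazane (transsilylation with loss of ammonia) needs no base or salt-forming reagent, so the hydrolytically labile hydrosilyl ether can be used after evaporation alone, and because both phenols are benzylated the C5 hydroxyl is the only site that can take up silicon.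

Step 13
Reactants: 19 {[(R)-7-(4-benzyloxy-3-methoxyphenyl)-1-(4-benzyloxy-3,5-dimethoxyphenyl)hept-5-yn-3-yl]oxy}dimethylsilane
Product: 20 (R,E)-3-[2-(4-benzyloxy-3-methoxyphenyl)ethylidene]-5-[2-(4-benzyloxy-3,5-dimethoxyphenyl)ethyl]-2,2-dimethyl-1-oxa-2-silacyclopentane
Conditions: Pt2[(CH2=CHSiMe2)2O]3 (0.5 mol% Pt), THF (0.05 M), rt
Reagents that add atoms: none
Why: The Si–H bond of 19 adds oxidatively to zerovalent platinum, the tethered C2–C3 triple bond coordinates and inserts syn, and reductive elimination leaves silicon on C3 and hydrogen on C2 on the same side, so the exocyclic alkene is E. The closest known reaction type is the platinum-catalysed intramolecular hydrosilylation of homopropargylic hydrosilyl ethers, used ahead of a Tamao oxidation to reach β-hydroxy ketones. The one ring formed, the 1-oxa-2-silacyclopentane made of O, Si, C3, C4 and C5, is closed in the 5-exo-dig mode. No stereocenter is created: C5 is a spectator, and the only new stereo element is the alkene geometry, which syn addition dictates. The selectivity required is regiochemical, silicon to C3 and not to C2, and the two-atom O–C5–C4 tether secures it, because syn addition in the endo sense would demand a trans double bond inside a six-membered ring. Dilution and the absence of any other Si–H acceptor (both phenols are capped as benzyl ethers and no alkene is present) should keep the addition intramolecular.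

Step 14
Reactants: 20 (R,E)-3-[2-(4-benzyloxy-3-methoxyphenyl)ethylidene]-5-[2-(4-benzyloxy-3,5-dimethoxyphenyl)ethyl]-2,2-dimethyl-1-oxa-2-silacyclopentane
Product: 22 (R)-1-[4-(benzyloxy)-3-methoxyphenyl]-7-[4-(benzyloxy)-3,5-dimethoxyphenyl]-5-hydroxyheptan-3-one, via enol 21 (not isolated)
Conditions: 30% aq H2O2, KF, KHCO3, THF/MeOH 1:1, rt
Reagents that add atoms: hydrogen peroxide, OO
Why: Tamao oxidation, in which fluoride-activated silicon takes up hydroperoxide, the vinyl group migrates from silicon to oxygen with retention and solvolysis of the Si–O bonds releases enol 21, delivers the C3 ketone by tautomerisation and the free C5 hydroxyl under bicarbonate buffering that should spare the β-hydroxy ketone from elimination or retro-aldol cleavage.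

Step 15
Reactants: 22 (R)-1-[4-(benzyloxy)-3-methoxyphenyl]-7-[4-(benzyloxy)-3,5-dimethoxyphenyl]-5-hydroxyheptan-3-one
Product: 23 (R)-5-hydroxy-7-(4-hydroxy-3,5-dimethoxyphenyl)-1-(4-hydroxy-3-methoxyphenyl)heptan-3-one
Conditions: H2 (1 atm), 10% Pd/C, EtOAc, rt
Reagents that add atoms: none
Why: Catalytic hydrogenolysis of the two aryl benzyl ethers over palladium on carbon under neutral conditions is selective over the aliphatic ketone and the non-benzylic secondary alcohol, so the target should be released without disturbing C5.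

Compound list
1 | syringaldehyde (4-hydroxy-3,5-dimethoxybenzaldehyde) | COc1cc(C=O)cc(OC)c1O | starting material
2 | 4-(benzyloxy)-3,5-dimethoxybenzaldehyde | COc1cc(C=O)cc(OC)c1OCc1ccccc1 | intermediate
3 | [4-(benzyloxy)-3,5-dimethoxyphenyl]methanol | COc1cc(CO)cc(OC)c1OCc1ccccc1 | intermediate
4 | 2-(benzyloxy)-5-(chloromethyl)-1,3-dimethoxybenzene | COc1cc(CCl)cc(OC)c1OCc1ccccc1 | intermediate
5 | allylmagnesium bromide | C=CC[Mg]Br | starting material
6 | 2-(benzyloxy)-5-(but-3-en-1-yl)-1,3-dimethoxybenzene | COc1cc(CCC=C)cc(OC)c1OCc1ccccc1 | intermediate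
7 | rac-2-{2-[4-(benzyloxy)-3,5-dimethoxyphenyl]ethyl}oxirane | COc1cc(CCC2CO2)cc(OC)c1OCc1ccccc1 | intermediate
8 | (R)-2-{2-[4-(benzyloxy)-3,5-dimethoxyphenyl]ethyl}oxirane | COc1cc(CC[C@@H]2CO2)cc(OC)c1OCc1ccccc1 | intermediate
9 | 4-(benzyloxy)-3-methoxybenzaldehyde | COc1cc(C=O)ccc1OCc1ccccc1 | starting material
10 | [4-(benzyloxy)-3-methoxyphenyl]methanol | COc1cc(CO)ccc1OCc1ccccc1 | intermediate
11 | 1-(benzyloxy)-4-(bromomethyl)-2-methoxybenzene | COc1cc(CBr)ccc1OCc1ccccc1 | intermediate
12 | ethynyltrimethylsilane | C#C[Si](C)(C)C | starting material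
13 | (trimethylsilyl)ethynylmagnesium bromide (not isolated) | C[Si](C)(C)C#C[Mg]Br | intermediate
14 | {3-[4-(benzyloxy)-3-methoxyphenyl]prop-1-yn-1-yl}trimethylsilane | COc1cc(CC#C[Si](C)(C)C)ccc1OCc1ccccc1 | intermediate
15 | 1-(benzyloxy)-2-methoxy-4-(prop-2-yn-1-yl)benzene | COc1cc(CC#C)ccc1OCc1ccccc1 | intermediate
16 | {3-[4-(benzyloxy)-3-methoxyphenyl]prop-1-yn-1-yl}lithium (not isolated) | COc1cc(CC#C[Li])ccc1OCc1ccccc1 | intermediate
17 | (R)-7-[4-(benzyloxy)-3-methoxyphenyl]-1-[4-(benzyloxy)-3,5-dimethoxyphenyl]hept-5-yn-3-ol | COc1cc(CC#CC[C@H](O)CCc2cc(OC)c(OCc3ccccc3)c(OC)c2)ccc1OCc1ccccc1 | intermediate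
18 | 1,1,3,3-tetramethyldisilazane | C[SiH](C)N[SiH](C)C | starting material
19 | {[(R)-7-(4-benzyloxy-3-methoxyphenyl)-1-(4-benzyloxy-3,5-dimethoxyphenyl)hept-5-yn-3-yl]oxy}dimethylsilane | COc1cc(CC#CC[C@H](O[SiH](C)C)CCc2cc(OC)c(OCc3ccccc3)c(OC)c2)ccc1OCc1ccccc1 | intermediate
20 | (R,E)-3-[2-(4-benzyloxy-3-methoxyphenyl)ethylidene]-5-[2-(4-benzyloxy-3,5-dimethoxyphenyl)ethyl]-2,2-dimethyl-1-oxa-2-silacyclopentane | COc1cc(C/C=C2\C[C@@H](CCc3cc(OC)c(OCc4ccccc4)c(OC)c3)O[Si]2(C)C)ccc1OCc1ccccc1 | intermediate
21 | (2E,5R)-1-[4-(benzyloxy)-3-methoxyphenyl]-7-[4-(benzyloxy)-3,5-dimethoxyphenyl]hept-2-ene-3,5-diol (not isolated) | COc1cc(C/C=C(/O)C[C@H](O)CCc2cc(OC)c(OCc3ccccc3)c(OC)c2)ccc1OCc1ccccc1 | intermediate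
22 | (R)-1-[4-(benzyloxy)-3-methoxyphenyl]-7-[4-(benzyloxy)-3,5-dimethoxyphenyl]-5-hydroxyheptan-3-one | COc1cc(CCC(=O)C[C@H](O)CCc2cc(OC)c(OCc3ccccc3)c(OC)c2)ccc1OCc1ccccc1 | intermediate
23 | (R)-5-hydroxy-7-(4-hydroxy-3,5-dimethoxyphenyl)-1-(4-hydroxy-3-methoxyphenyl)heptan-3-one | COc1cc(CCC(=O)C[C@H](O)CCc2cc(OC)c(O)c(OC)c2)ccc1O | target

Total step count: 15.
Longest linear sequence: 11 steps (steps 1 to 6 from syringaldehyde, then steps 11 to 15). The ring A branch contributes steps 7 to 10.

Steps most likely to fail

Step 13. The Si–H ether may hydrolyse or redistribute before ring closure, hydrosilylation may occur between molecules, or a platinum hydride may move the new exocyclic double bond toward ring A. Each of these loses or misplaces the C3–Si bond on which the ketone depends. The fallback replaces the silicon tether by a carbonate tether. Setting out from 17, Boc2O and DMAP in MeCN give the tert-butyl carbonate F1. Ph3PAuNTf2 (monovalent gold) in CH2Cl2 then activates the triple bond for 6-exo-dig attack of the carbonate carbonyl oxygen at C3, with loss of 2-methylpropene, to give the cyclic enol carbonate F2. Hydrolysis with LiOH in THF/H2O at 0 °C releases the C3 ketone and the C5 hydroxyl, and the route is rejoined at 22. This draws on the known gold-catalysed cyclisation of homopropargylic tert-butyl carbonates.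

Step 11. Proton transfer from the doubly activated benzylic propargylic CH2 at C1 to the acetylide may lead to allenyl species, or the Lewis acid may rearrange the epoxide before the C–C bond forms. The fallback makes the C1–C2 bond last and never lithiates 15. Setting out from 8, lithium acetylide–ethylenediamine complex (LiC≡CH·H2NCH2CH2NH2) in DMSO at rt opens the epoxide at its terminal carbon to give (R)-1-[4-(benzyloxy)-3,5-dimethoxyphenyl]hex-5-yn-3-ol F3. EtMgBr (2 equiv) in THF converts it into the bis(bromomagnesium) derivative F4, whose alkynyl terminus is coupled with bromide 11 under CuBr catalysis as in step 9, coming back to the route at 17.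

Step 9. Wurtz-type homocoupling or self-alkylation of the electron-rich benzylic bromide may outpace the copper-mediated cross-coupling. The fallback forms the same C1–C2 bond by carbonyl addition. Setting out from 9, commercial lithium (trimethylsilyl)acetylide (LiC≡CSiMe3) in THF at −78 °C gives the racemic propargylic alcohol F5. Ionic hydrogenation with Et3SiH and CF3CO2H in CH2Cl2 at 0 °C then removes the benzylic hydroxyl through the aryl-stabilised propargylic cation and returns to the route at 14, bypassing 10 and 11.

Further compounds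
F1 | step 13 | tert-butyl (R)-{7-[4-(benzyloxy)-3-methoxyphenyl]-1-[4-(benzyloxy)-3,5-dimethoxyphenyl]hept-5-yn-3-yl} carbonate | COc1cc(CC#CC[C@H](OC(=O)OC(C)(C)C)CCc2cc(OC)c(OCc3ccccc3)c(OC)c2)ccc1OCc1ccccc1
F2 | step 13 | (R,Z)-4-{2-[4-(benzyloxy)-3-methoxyphenyl]ethylidene}-6-{2-[4-(benzyloxy)-3,5-dimethoxyphenyl]ethyl}-1,3-dioxan-2-one | COc1cc(C/C=C2/C[C@@H](CCc3cc(OC)c(OCc4ccccc4)c(OC)c3)OC(=O)O2)ccc1OCc1ccccc1
F3 | step 11 | (R)-1-[4-(benzyloxy)-3,5-dimethoxyphenyl]hex-5-yn-3-ol | COc1cc(CC[C@@H](O)CC#C)cc(OC)c1OCc1ccccc1
F4 | step 11 | bis(bromomagnesium) derivative of F3 (bromomagnesium alkoxide at O3, alkynylmagnesium bromide at C6) | COc1cc(CC[C@@H](O[Mg]Br)CC#C[Mg]Br)cc(OC)c1OCc1ccccc1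
F5 | step 9 | rac-1-[4-(benzyloxy)-3-methoxyphenyl]-3-(trimethylsilyl)prop-2-yn-1-ol | COc1cc(C(O)C#C[Si](C)(C)C)ccc1OCc1ccccc1
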